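**Retrosynthetic overview**
- Last step is fluoride desilylation. Before it, the only ring that has to be made, the pyran ring (ring C), is closed by intramolecular Mitsunobu O1–C2 etherification of an acyclic 2,3-diarylpropan-1-ol.
- Key disconnection C3–C1': the alpha-carbon of a ring A 3-arylpropanal is made electrophilic as a chiral enamine radical cation (an enolonium equivalent) and is captured by the nucleophilic ring B arene. The (R) centre at C3 is set in this step.
- Ring A aldehyde: 2-iodoresorcinol, then B-alkyl Suzuki coupling (hydroxy-isopentyl chain), iodination/acetylation, and Heck reaction with allyl alcohol.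
- Ring B arene: 4-bromoresorcinol, then bis-silyl ether, then gamma-selective allyl–aryl Suzuki coupling (1,1-dimethylallyl group).
- Ring order: rings A and B are bought as resorcinols; ring C is formed in the second-to-last step.

Assumption: 2-iodoresorcinol, 4-bromoresorcinol, prenylboronic acid pinacol ester and the (2S,5S)-imidazolidinone catalyst are taken as inexpensive catalogue items.

**Step 1**
Reactants: 1 2-iodobenzene-1,3-diol; 2 2-methylbut-3-en-2-ol
Product: 4 2-(3-hydroxy-3-methylbutyl)benzene-1,3-diol, via alkylborane 3 (not isolated)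
Conditions: 2, 9-BBN (1.5 equiv), THF, 0 °C → rt; then 1, PdCl2[1,1'-bis(diphenylphosphino)ferrocene] (5 mol%), 3 M aq. K3PO4, THF/DMF, 60 °C
Reagents that add atoms: none
Why: B-alkyl Suzuki–Miyaura coupling; anti-Markovnikov hydroboration puts boron on the terminal carbon, and the primary alkyl group is then transferred to the aryl iodide under aqueous base that tolerates the phenoxides and the tertiary alcohol.

**Step 2**
Reactants: 4 2-(3-hydroxy-3-methylbutyl)benzene-1,3-diol
Product: 6 2-(3-hydroxy-3-methylbutyl)-4-iodo-1,3-phenylene diacetate, via iodoresorcinol 5 (not isolated)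
Conditions: NIS (1.0 equiv), MeCN, −20 °C; then pyridine, Ac2O (2.5 equiv), 0 °C → rt
Reagents that add atoms: N-iodosuccinimide, O=C1CCC(=O)N1I; acetic anhydride, CC(=O)OC(C)=O
Why: Electrophilic aromatic iodination of the symmetric 2-alkylresorcinol can only occur at the equivalent 4/6 positions, and one equivalent of NIS in the cold stops at the mono-iodide; acetylation of both phenols then makes ring A electron-poor for step 6 while the tertiary alcohol stays free.

**Step 3**
Reactants: 6 2-(3-hydroxy-3-methylbutyl)-4-iodo-1,3-phenylene diacetate; 7 prop-2-en-1-ol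
Product: 8 2-(3-hydroxy-3-methylbutyl)-4-(3-oxopropyl)-1,3-phenylene diacetate
Conditions: Pd(OAc)2 (3 mol%), Bu4NCl, NaHCO3, DMF, 45 °C
Reagents that add atoms: none
Why: Heck reaction with allyl alcohol under ligand-free phase-transfer (Jeffery) conditions; aryl–palladium insertion at the terminal carbon and beta-hydride elimination towards the carbinol give an enol that tautomerises to the 3-arylpropanal.

**Step 4**
Reactants: 9 4-bromobenzene-1,3-diol
Product: 10 1-bromo-2,4-bis(tert-butyldimethylsilyloxy)benzene
Conditions: TBSCl (2.3 equiv), imidazole, DMF, rt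
Reagents that add atoms: tert-butyldimethylsilyl chloride, CC(C)(C)[Si](C)(C)Cl
Why: Standard silylation of both phenols; the silyl ethers keep ring B electron-rich, survive oxidant, hydride and Mitsunobu conditions, and come off with fluoride without acid.

**Step 5**
Reactants: 10 1-bromo-2,4-bis(tert-butyldimethylsilyloxy)benzene; 11 4,4,5,5-tetramethyl-2-(3-methylbut-2-en-1-yl)-1,3,2-dioxaborolane
Product: 12 2,4-bis(tert-butyldimethylsilyloxy)-1-(2-methylbut-3-en-2-yl)benzene
Conditions: Pd(OAc)2 (3 mol%), 1,1'-bis(di-tert-butylphosphino)ferrocene (4 mol%), K3PO4, THF/H2O (10:1), 40 °C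
Reagents that add atoms: none
Why: Gamma-selective Suzuki–Miyaura allyl–aryl coupling; SE2' transmetalation places palladium on the tertiary allyl terminus, and the bulky electron-rich bisphosphine drives reductive elimination before allyl isomerisation, giving the 1,1-dimethylallyl arene.

**Step 6 (key step)**
Reactants: 8 2-(3-hydroxy-3-methylbutyl)-4-(3-oxopropyl)-1,3-phenylene diacetate; 12 2,4-bis(tert-butyldimethylsilyloxy)-1-(2-methylbut-3-en-2-yl)benzene (2.5 equiv, excess recovered)
Product: 14 4-[(2R)-2-{2,4-bis(tert-butyldimethylsilyloxy)-5-(2-methylbut-3-en-2-yl)phenyl}-3-hydroxypropyl]-2-(3-hydroxy-3-methylbutyl)benzene-1,3-diol, via aldehyde 13 (not isolated)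
Conditions: (2S,5S)-5-benzyl-2-tert-butyl-3-methylimidazolidin-4-one·CF3CO2H (20 mol%), (NH4)2Ce(NO3)6 (2.2 equiv), NaHCO3, H2O (2 equiv), DME, −20 °C; cold aqueous work-up; then LiBH4 (4 equiv), THF/MeOH, −20 → 0 °C
Reagents that add atoms: none
Why: Proposed new method: the chiral enamine of 8 is oxidised by one electron (tetravalent cerium) to a 3π-electron radical cation whose alpha-carbon is electrophilic (an enolonium equivalent); the only strongly nucleophilic carbon of 12 (ortho to one silyloxy group, para to the other) adds to the Si face that the benzyl arm of the (2S,5S) catalyst leaves open, and a second one-electron oxidation with proton loss rearomatises to the (R)-aldehyde 13, which LiBH4 reduces at once while also cleaving both aryl acetates; the diacetate keeps ring A from competing as nucleophile, and the closest known reactions are organo-SOMO alpha-allylation, intermolecular alpha-heteroarylation with N-Boc-pyrrole and intramolecular alpha-arylation of aldehydes.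

**Step 7**
Reactants: 14 4-[(2R)-2-{2,4-bis(tert-butyldimethylsilyloxy)-5-(2-methylbut-3-en-2-yl)phenyl}-3-hydroxypropyl]-2-(3-hydroxy-3-methylbutyl)benzene-1,3-diol
Product: 15 (3R)-3-[2,4-bis(tert-butyldimethylsilyloxy)-5-(2-methylbut-3-en-2-yl)phenyl]-8-(3-hydroxy-3-methylbutyl)chroman-7-ol
Conditions: PPh3 (1.3 equiv), DIAD (1.3 equiv), THF (0.02 M), 0 °C → rt
Reagents that add atoms: none
Why: Intramolecular Mitsunobu etherification; only the primary alcohol is activated and the neighbouring ring A phenol closes the six-membered ring (6-exo-tet), while the tertiary alcohol is inert, the other ring A phenol cannot reach, the silyl groups block dihydrobenzofuran formation from ring B, and the stereocentre is not involved.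

**Step 8**
Reactants: 15 (3R)-3-[2,4-bis(tert-butyldimethylsilyloxy)-5-(2-methylbut-3-en-2-yl)phenyl]-8-(3-hydroxy-3-methylbutyl)chroman-7-ol
Product: 16 4-[(3R)-7-hydroxy-8-(3-hydroxy-3-methylbutyl)-3,4-dihydro-2H-chromen-3-yl]-6-(2-methylbut-3-en-2-yl)benzene-1,3-diol
Conditions: Bu4NF (2.5 equiv), AcOH (2.5 equiv), THF, 0 °C
Reagents that add atoms: none
Why: Fluoride desilylation of the two aryl silyl ethers under acetic acid buffering; no strong acid is used, so neither the tertiary alcohol nor the 1,1-dimethylallyl group cyclises onto its neighbouring phenol, and the alkene and the C3 centre are untouched.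

**Compound list**
1 | 2-iodobenzene-1,3-diol | Oc1cccc(O)c1I | starting material
2 | 2-methylbut-3-en-2-ol | C=CC(C)(C)O | starting material
3 | 4-(9-borabicyclo[3.3.1]nonan-9-yl)-2-methylbutan-2-ol | CC(C)(O)CCB1C2CCCC1CCC2 | intermediate
4 | 2-(3-hydroxy-3-methylbutyl)benzene-1,3-diol | CC(C)(O)CCc1c(O)cccc1O | intermediate
5 | 2-(3-hydroxy-3-methylbutyl)-4-iodobenzene-1,3-diol | CC(C)(O)CCc1c(O)ccc(I)c1O | intermediate
6 | 2-(3-hydroxy-3-methylbutyl)-4-iodo-1,3-phenylene diacetate | CC(=O)Oc1ccc(I)c(OC(C)=O)c1CCC(C)(C)O | intermediate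
7 | prop-2-en-1-ol | C=CCO | starting material
8 | 2-(3-hydroxy-3-methylbutyl)-4-(3-oxopropyl)-1,3-phenylene diacetate | CC(=O)Oc1ccc(CCC=O)c(OC(C)=O)c1CCC(C)(C)O | intermediate
9 | 4-bromobenzene-1,3-diol | Oc1ccc(Br)c(O)c1 | starting material
10 | 1-bromo-2,4-bis(tert-butyldimethylsilyloxy)benzene | CC(C)(C)[Si](C)(C)Oc1ccc(Br)c(O[Si](C)(C)C(C)(C)C)c1 | intermediate
11 | 4,4,5,5-tetramethyl-2-(3-methylbut-2-en-1-yl)-1,3,2-dioxaborolane | CC(C)=CCB1OC(C)(C)C(C)(C)O1 | starting material
12 | 2,4-bis(tert-butyldimethylsilyloxy)-1-(2-methylbut-3-en-2-yl)benzene | C=CC(C)(C)c1ccc(O[Si](C)(C)C(C)(C)C)cc1O[Si](C)(C)C(C)(C)C | intermediate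
13 | 4-[(2R)-2-{2,4-bis(tert-butyldimethylsilyloxy)-5-(2-methylbut-3-en-2-yl)phenyl}-3-oxopropyl]-2-(3-hydroxy-3-methylbutyl)-1,3-phenylene diacetate | C=CC(C)(C)c1cc([C@H](C=O)Cc2ccc(OC(C)=O)c(CCC(C)(C)O)c2OC(C)=O)c(O[Si](C)(C)C(C)(C)C)cc1O[Si](C)(C)C(C)(C)C | intermediate
14 | 4-[(2R)-2-{2,4-bis(tert-butyldimethylsilyloxy)-5-(2-methylbut-3-en-2-yl)phenyl}-3-hydroxypropyl]-2-(3-hydroxy-3-methylbutyl)benzene-1,3-diol | C=CC(C)(C)c1cc([C@H](CO)Cc2ccc(O)c(CCC(C)(C)O)c2O)c(O[Si](C)(C)C(C)(C)C)cc1O[Si](C)(C)C(C)(C)C | intermediate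
15 | (3R)-3-[2,4-bis(tert-butyldimethylsilyloxy)-5-(2-methylbut-3-en-2-yl)phenyl]-8-(3-hydroxy-3-methylbutyl)chroman-7-ol | C=CC(C)(C)c1cc([C@@H]2COc3c(ccc(O)c3CCC(C)(C)O)C2)c(O[Si](C)(C)C(C)(C)C)cc1O[Si](C)(C)C(C)(C)C | intermediate
16 | 4-[(3R)-7-hydroxy-8-(3-hydroxy-3-methylbutyl)-3,4-dihydro-2H-chromen-3-yl]-6-(2-methylbut-3-en-2-yl)benzene-1,3-diol | C=CC(C)(C)c1cc([C@@H]2COc3c(ccc(O)c3CCC(C)(C)O)C2)c(O)cc1O | target

**Totals**
Total step count: 8. Longest linear sequence: 6 (steps 1, 2, 3, 6, 7, 8); the ring B branch is steps 4 and 5.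

**Three steps most likely to fail**

Step 6 (highest risk). Intermolecular capture of the enamine radical cation by a benzenoid arene is unprecedented. The silyl ethers make 12 less nucleophilic than a methyl ether, the attacked carbon sits next to a bulky silyloxy group, and the oxidant may attack 12 itself. Fallback: reverse the polarity of the arene instead of the aldehyde. It sets out from 12 and 8. Treating 12 with [hydroxy(tosyloxy)iodo]mesitylene in CF3CH2OH at rt puts iodine on the same ring carbon and gives [2,4-bis(tert-butyldimethylsilyloxy)-5-(2-methylbut-3-en-2-yl)phenyl](mesityl)iodonium tosylate F1. Then 8 and F1 are joined with CuBr (10 mol%), the same (2S,5S)-imidazolidinone as its trichloroacetate salt and NaHCO3 in toluene/Et2O at rt. Here the nucleophilic enamine attacks an electrophilic aryl–copper species (trivalent copper) on the same open Si face. The fallback comes back to the route at 13, which is reduced to 14 as in step 6.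

Step 5. The hindered ortho-silyloxy aryl bromide may let the allyl–palladium isomerise and give the linear prenyl arene, and aqueous base may partly cleave the silyl ethers. Fallback: build the quaternary carbon by SN2' allylation of an organocopper reagent. It sets out from 10. Bromine–lithium exchange (t-BuLi, 2 equiv, Et2O, −78 °C, kept cold to avoid silyl migration) gives 2,4-bis(tert-butyldimethylsilyloxy)phenyllithium F2. CuI converts it into 2,4-bis(tert-butyldimethylsilyloxy)phenylcopper F3. BF3·OEt2 followed by 1-bromo-3-methylbut-2-ene at −78 → −30 °C directs attack to the gamma carbon of the allylic bromide. The fallback comes back to the route at 12.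

Step 1. The unprotected, electron-rich, doubly ortho-substituted aryl iodide may undergo slow oxidative addition or protodeiodination, and the free tertiary alcohol consumes some borane. Fallback: alkene insertion followed by reduction instead of sp3-boron coupling. It sets out from 1 and 2. A Heck reaction (Pd(OAc)2, tri(o-tolyl)phosphine, Et3N, MeCN, 80 °C) gives (E)-2-(3-hydroxy-3-methylbut-1-en-1-yl)benzene-1,3-diol F4, which is hydrogenated at once (H2, 1 atm, Pd/C, EtOAc) before it can cyclise to a chromene. The fallback comes back to the route at 4.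

**Further compounds**
F1 | step 6 | [2,4-bis(tert-butyldimethylsilyloxy)-5-(2-methylbut-3-en-2-yl)phenyl](2,4,6-trimethylphenyl)iodonium 4-methylbenzenesulfonate | C=CC(C)(C)c1cc([I+]c2c(C)cc(C)cc2C)c(O[Si](C)(C)C(C)(C)C)cc1O[Si](C)(C)C(C)(C)C.Cc1ccc(S(=O)(=O)[O-])cc1
F2 | step 5 | 2,4-bis(tert-butyldimethylsilyloxy)phenyllithium | [Li]c1ccc(O[Si](C)(C)C(C)(C)C)cc1O[Si](C)(C)C(C)(C)C
F3 | step 5 | 2,4-bis(tert-butyldimethylsilyloxy)phenylcopper | [Cu]c1ccc(O[Si](C)(C)C(C)(C)C)cc1O[Si](C)(C)C(C)(C)C
F4 | step 1 | (E)-2-(3-hydroxy-3-methylbut-1-en-1-yl)benzene-1,3-diol | CC(C)(O)/C=C/c1c(O)cccc1O
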